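## Retrosynthetic overview
- Bilagrewin ⇒ desilylation of the phenol ⇒ Wittig two-carbon homologation of the benzodioxane-7-carbaldehyde to the (E)-enal.
- The benzodioxane core (both C–O bonds, the dioxane ring and the trans-2,3 stereocenters) comes from one catalytic asymmetric inverse-demand hetero-Diels–Alder reaction. The partners are an o-quinone, made by oxidative dearomatization of 5-hydroxyvanillin, and (E)-4-silyloxy-sinapyl alcohol.
- Only one ring is formed (the dioxane, in the key step). Both aromatic rings come intact from lignin-type feedstocks (syringaldehyde and 5-hydroxyvanillin).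

**Assumptions**
- The cycloaddition gives the lignin-type β-O-4 regiochemistry: the alkene carbon bearing CH₂OH bonds to the quinone oxygen that is para to CHO and flanked by OMe.
- The box ligand antipode that furnishes the (2S,3S) product is the one used.
- Simple reagents and metal salts (Cu(OTf)₂, Ag₂O, DIBAL-H, TBAF and so on) are named only in the conditions and are not numbered. The chiral ligand is numbered because it is a separately purchased starting material.

## Route

**Step 1**
Reactants: 1 (syringaldehyde), 2 (TBSCl)
Product: 3 (4-(tert-butyldimethylsilyloxy)-3,5-dimethoxybenzaldehyde)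
Conditions: imidazole, DMF, rt
Reagents that add atoms: TBSCl, CC(C)(C)[Si](C)(C)Cl
Why: O-Silylation of the phenol keeps it from being oxidized or acting as a nucleophile toward the quinone later.

**Step 2**
Reactants: 3, 4 (triethyl phosphonoacetate)
Product: 5 (ethyl (E)-3-(4-TBSO-3,5-dimethoxyphenyl)acrylate)
Conditions: LiCl, DBU, MeCN, rt
Reagents that add atoms: triethyl phosphonoacetate, CCOC(=O)CP(=O)(OCC)OCC
Why: A Horner–Wadsworth–Emmons olefination under Masamune–Roush conditions gives the E-enoate and is mild enough to leave the aryl silyl ether intact.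

**Step 3**
Reactant: 5
Product: 6 ((E)-3-(4-TBSO-3,5-dimethoxyphenyl)prop-2-en-1-ol)
Conditions: DIBAL-H (2.5 equiv), CH₂Cl₂, –78 → 0 °C
Reagents that add atoms: none
Why: DIBAL-H reduces the ester 1,2 to the allylic alcohol without touching the alkene, so the E geometry that dictates the trans relationship of C2/C3 is preserved (ester reduction).

**Step 4**
Reactant: 7 (5-hydroxyvanillin)
Product: 8 (5-formyl-3-methoxy-1,2-benzoquinone)
Conditions: Ag₂O, MgSO₄, CH₂Cl₂, 0 °C, 15 min; filter cold and use at once
Reagents that add atoms: none
Why: Two-electron oxidation of the catechol dearomatizes the ring and gives the O=C–C=O heterodiene needed for the next step (Ag(I) catechol-to-o-quinone oxidation).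

**Step 5**
Reactants: 8 (1.5 equiv), 6; chiral ligand 10 (tBu-box, 11 mol%; the antipode that gives (2S,3S)-9)
Product: 9 ((2S,3S)-2-(4-TBSO-3,5-dimethoxyphenyl)-3-(hydroxymethyl)-5-methoxy-2,3-dihydro-1,4-benzodioxine-7-carbaldehyde)
Conditions: Cu(OTf)₂ (10 mol%), 10 (11 mol%), 4 Å MS, CH₂Cl₂, –40 °C, 12 h
Reagents that add atoms: none
Why: Proposed new method: Cu(II)–box chelates the 1,2-dione and the electron-rich styrene adds across O=C–C=O in an asynchronous inverse-demand [4+2]. The closest known chemistry is o-quinone + styrene cycloaddition to 2-aryl-1,4-benzodioxanes, and Cu–box-catalyzed hetero-Diels–Alder reactions of 1,2-dicarbonyls. Suprafacial addition of the (E)-alkene gives the trans-2,3 relationship. The tBu groups shield one face of the chelated quinone and set the absolute configuration. The nucleophilic carbon bearing CH₂OH bonds to the oxygen para to CHO (flanked by OMe), and the benzylic carbon closes onto the other oxygen, by analogy with lignin β-O-4 coupling.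

**Step 6**
Reactants: 9, 11 (formylmethylene-triphenylphosphorane)
Product: 12 (TBS-protected bilagrewin, the enal)
Conditions: toluene, 90 °C, 24 h
Reagents that add atoms: Ph₃P=CHCHO, O=CC=P(c1ccccc1)(c1ccccc1)c1ccccc1
Why: A Wittig reaction of a stabilized ylide adds CH=CHCHO with E selectivity and tolerates the free primary alcohol. Neither stereocenter is touched, because neither has an acidic α-H.

**Step 7**
Reactant: 12
Product: 13 (bilagrewin)
Conditions: TBAF/AcOH (1:1 buffered), THF, 0 °C, 1 h
Reagents that add atoms: none
Why: Fluoride removes the phenolic TBS group (Si–O cleavage), and buffering with AcOH protects the enal and the stereocenters from base.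

## Compound list
1 | syringaldehyde | COc1cc(C=O)cc(OC)c1O | starting material
2 | tert-butyldimethylsilyl chloride | CC(C)(C)[Si](C)(C)Cl | starting material
3 | 4-TBSO-3,5-dimethoxybenzaldehyde | COc1cc(C=O)cc(OC)c1O[Si](C)(C)C(C)(C)C | intermediate
4 | triethyl phosphonoacetate | CCOC(=O)CP(=O)(OCC)OCC | starting material
5 | ethyl (E)-3-(4-TBSO-3,5-dimethoxyphenyl)acrylate | CCOC(=O)/C=C/c1cc(OC)c(O[Si](C)(C)C(C)(C)C)c(OC)c1 | intermediate
6 | (E)-3-(4-TBSO-3,5-dimethoxyphenyl)prop-2-en-1-ol | COc1cc(/C=C/CO)cc(OC)c1O[Si](C)(C)C(C)(C)C | intermediate
7 | 5-hydroxyvanillin (3,4-dihydroxy-5-methoxybenzaldehyde) | COc1cc(C=O)cc(O)c1O | starting material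
8 | 5-formyl-3-methoxy-1,2-benzoquinone | O=CC1=CC(=O)C(=O)C(OC)=C1 | intermediate
9 | (2S,3S)-benzodioxane aldehyde, TBS-protected | COc1cc([C@@H]2Oc3cc(C=O)cc(OC)c3O[C@H]2CO)cc(OC)c1O[Si](C)(C)C(C)(C)C | intermediate
10 | 2,2'-isopropylidenebis(4-tert-butyl-2-oxazoline) (one enantiomer; stereochemistry not shown) | CC(C)(C1=NC(C(C)(C)C)CO1)C1=NC(C(C)(C)C)CO1 | starting material (commercial chiral ligand)
11 | (triphenylphosphoranylidene)acetaldehyde | O=CC=P(c1ccccc1)(c1ccccc1)c1ccccc1 | starting material
12 | TBS-protected bilagrewin | COc1cc([C@@H]2Oc3cc(/C=C/C=O)cc(OC)c3O[C@H]2CO)cc(OC)c1O[Si](C)(C)C(C)(C)C | intermediate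
13 | bilagrewin | COc1cc([C@@H]2Oc3cc(/C=C/C=O)cc(OC)c3O[C@H]2CO)cc(OC)c1O | target

## Totals
- Total steps: 7.
- Longest linear sequence: 6 steps (1 → 3 → 5 → 6 → 9 → 12 → 13), with step 4 running in parallel to make 8.

## Three steps most likely to fail
1. **Step 5 (hetero-Diels–Alder).** Regiochemistry, enantioselectivity and competing quinone redox or C–C addition are all uncertain.
   - Fallback: replace it with the Ag₂O biomimetic oxidative radical coupling of 7 with 6, which follows lignin β-O-4 regiochemistry and gives racemic material. Separate the regioisomers, then resolve the primary alcohol as its (–)-camphanate diastereomers.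
2. **Step 4 (quinone generation).** The formyl-substituted o-quinone may be too electrophilic and unstable to isolate.
   - Fallback: oxidize the dimethyl acetal of 7, which gives a more donor-substituted and more stable quinone that may also favor the desired regiochemistry. Carry the acetal through the cycloaddition and hydrolyze it (PPTS, aqueous acetone) before the Wittig reaction.
3. **Step 6 (Wittig homologation).** The electron-rich, hindered benzaldehyde may react sluggishly with the stabilized ylide.
   - Fallback: use Ph₃P=CHCO₂Et, then DIBAL-H to the cinnamyl alcohol, then chemoselective MnO₂ oxidation of the allylic alcohol, which leaves the aliphatic CH₂OH untouched.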